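**Plan**

1. Retrosynthesis: remove the two O4 sulfate esters and both acetonides, then cut C7=C8 and C7'=C8' (twofold Julia–Lythgoe olefination of all-E crocetindial, C8–C8', with two copies of one ring C7 sulfone). Within the ring, cut C1–C6, then C6=C7 (vinyl sulfone), C4–C5 (aldol) and C1–C2 (epoxide opening).
2. Forward: the open chain C1–C7 is built first, the only carbocycle (C1–C6) is closed by forming the C1–C6 bond, two such rings are joined to the C20 polyene, and deprotection and sulfation come last.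
3. Enabling feature: in each cyclohexane end ring the quaternary gem-dimethyl carbon C1 is bonded directly to C6, the tertiary ring carbon that carries the polyene. C1 can therefore arise as a tertiary radical from an isopropenyl group and C6 as the β-carbon of a C6=C7 vinyl sulfone, whose sulfone later builds C7=C8.
4. Stereochemistry: C3 from (S)-glycidol; C4 and C5 from an Evans syn aldol matched with the Cornforth/Felkin bias of the α-silyloxy aldehyde; C6 from the chair-like 6-exo radical closure (side arm trans to the C5 methyl); alkene geometry from all-E crocetindial and the E-selective Julia elimination; O4 versus O3 from a stannylene acetal.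

Key step: step 9

Remarks: carotenoid numbering is used for all intermediates (ring C1–C6 with C1 gem-dimethyl, C3/C4 oxygenated, C5 methyl, C6 bearing the chain; chain C7–C15; primes for the second half). Crocetindial (15) is taken as a purchased C20 building block. The target is written, as drawn, as the free bis(hydrogen sulfate), released from its salt by cation exchange in the cold.

**Route**

Step 1
Reactants: 1 (S)-glycidol; 2 isopropenylmagnesium bromide
Product: 3 (R)-4-methylpent-4-ene-1,2-diol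
Conditions: 2 (2.5 equiv), CuI (10 mol %), THF, −30 → 0 °C; aq. NH4Cl
Reagents that add atoms: none
Why: Copper-catalysed Grignard opening of the terminal epoxide at its CH2 carbon (the first equivalent only deprotonates the hydroxyl) forms C1–C2 without touching the carbinol carbon, so the configuration of 1 becomes C3 of the target.

Step 2
Reactants: 3
Product: 4 (R)-4-methyl-1,2-bis(triethylsilyloxy)pent-4-ene
Conditions: Et3SiCl (2.3 equiv), imidazole, CH2Cl2, 0 °C → rt
Reagents that add atoms: chlorotriethylsilane, CC[Si](Cl)(CC)CC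
Why: Routine silyl ether formation on both hydroxyls; no stereocentre is affected.

Step 3
Reactants: 4
Product: 5 (R)-4-methyl-2-(triethylsilyloxy)pent-4-enal
Conditions: (COCl)2, DMSO, CH2Cl2, −78 → −40 °C; Et3N, −78 → 0 °C
Reagents that add atoms: none
Why: Under Swern conditions a primary triethylsilyl ether is oxidised directly to the aldehyde while the secondary silyl ether stays (chemoselective Swern oxidation); the cold, buffered conditions and immediate use should preserve the α-stereocentre.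

Step 4
Reactants: 5; 6 (S)-4-benzyl-3-propionyloxazolidin-2-one
Product: 8 syn-aldol adduct (2S,3S,4R in the acyl chain), via Z-dibutylboron enolate 7 (not isolated)
Conditions: 6, Bu2BOTf, Et3N, CH2Cl2, 0 °C; 5, −78 → 0 °C; pH 7 phosphate buffer, MeOH, 30 % H2O2, 0 °C
Reagents that add atoms: none
Why: Evans syn aldol: the Z-boron enolate reacts through a closed chair transition state on the face away from the benzyl group, which sets C5 and C4, and this sense coincides with the Cornforth/Felkin 3,4-anti preference of the (R)-α-silyloxy aldehyde (matched pair).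

Step 5
Reactants: 8
Product: 9 (2S,3S,4R)-3-hydroxy-N-methoxy-N,2,6-trimethyl-4-(triethylsilyloxy)hept-6-enamide
Conditions: MeNH(OMe)·HCl, AlMe3, CH2Cl2, −20 → 0 °C; aq. KNaC4H4O6
Reagents that add atoms: N,O-dimethylhydroxylamine hydrochloride, CNOC.Cl
Why: Aluminium-amide transamination to the Weinreb amide is directed to the exocyclic carbonyl by the free β-hydroxyl and releases the auxiliary without affecting any stereocentre.

Step 6
Reactants: 9
Product: 10 (2S)-2-[(4S,5R)-2,2-dimethyl-5-(2-methylprop-2-enyl)-1,3-dioxolan-4-yl]-N-methoxy-N-methylpropanamide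
Conditions: Me2C(OMe)2, CSA (10 mol %), acetone, 0 °C → rt; Et3N
Reagents that add atoms: 2,2-dimethoxypropane, COC(C)(C)OC
Why: Acid-catalysed transketalisation: the C4 hydroxyl forms a mixed ketal whose oxocarbenium ion is captured by the neighbouring silyloxy oxygen with transfer of the silyl group to methanol, so the cis-dioxolane forms without a free γ-hydroxy amide that could lactonise.

Step 7
Reactants: 10
Product: 11 (2S)-2-[(4S,5R)-2,2-dimethyl-5-(2-methylprop-2-enyl)-1,3-dioxolan-4-yl]propanal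
Conditions: i-Bu2AlH, THF, −78 °C; aq. KNaC4H4O6
Reagents that add atoms: none
Why: Hydride reduction of a Weinreb amide stops at the chelated tetrahedral stage and gives the aldehyde on work-up; at −78 °C the α-methyl stereocentre and the acetonide should be untouched.

Step 8
Reactants: 11; 12 diethyl [(phenylsulfonyl)methyl]phosphonate
Product: 13 (E)-vinyl sulfone with isopropenyl group and C3/C4 acetonide (key-step precursor)
Conditions: 12, LiCl, DBU, MeCN, 0 °C → rt
Reagents that add atoms: none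
Why: Horner–Wadsworth–Emmons olefination under Masamune–Roush conditions; the mild base should spare the epimerisable α-methyl aldehyde and the sulfonyl-stabilised phosphonate gives the E-alkene.

Step 9
Reactants: 13
Product: 14 ring C7 phenyl sulfone, (3aS,4R,5R,7aR)-2,2,4,6,6-pentamethyl-5-[(phenylsulfonyl)methyl]hexahydro-1,3-benzodioxole
Conditions: Fe(acac)3 (0.5 equiv), PhSiH3 (2.5 equiv), EtOH–(CH2OH)2 (5:1), 60 °C, dilute
Reagents that add atoms: none
Why: Fe(acac)3 and PhSiH3 in ethanol form an iron hydride that transfers a hydrogen atom to the terminal CH2 of the isopropenyl group (Markovnikov metal-hydride hydrogen-atom transfer), which turns that carbon into the second methyl of the gem-dimethyl pair and leaves a nucleophilic tertiary radical at C1. The radical adds to C6, the β-carbon of the vinyl sulfone, in a 6-exo-trig closure that forms the C1–C6 bond and the cyclohexane; the α-sulfonyl radical at C7 is then reduced by divalent iron and protonated by ethanol. The closest known reaction type is the iron-hydride reductive olefin coupling (radical conjugate addition of an unactivated alkene to an acceptor alkene), used here intramolecularly. The only new stereocentre, C6, is set by a chair-like transition state with the C5 methyl, the C4 oxygen and the sulfonylvinyl group equatorial, so the CH2SO2Ph arm ends trans to the C5 methyl; the flipped chair would push the C5 methyl into a 1,3-diaxial clash with a C1 methyl. The step needs hydrogen-atom transfer to the electron-rich 1,1-disubstituted alkene rather than to the vinyl sulfone, and exo rather than endo addition; both follow from polarity matching (attack at C6 gives the sulfonyl-stabilised radical), and the neutral medium spares the acetonide.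

Step 10
Reactants: 14 (2.3 equiv); 15 crocetindial
Product: 18 bis(β-benzoyloxy sulfone), via lithiated sulfone 16 (not isolated), via dilithium bis-alkoxide 17 (not isolated)
Conditions: 14, n-BuLi, THF, −78 °C; 15, THF, −78 → −50 °C; BzCl, −78 °C → rt; dark
Reagents that add atoms: benzoyl chloride, O=C(Cl)c1ccccc1
Why: First stage of the Julia–Lythgoe olefination: the α-sulfonyl carbanion adds 1,2 to both aldehyde groups and in-flask benzoylation blocks retro-addition; the C7/C8 and C7'/C8' stereocentres form as mixtures and are erased in step 11.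

Step 11
Reactants: 18
Product: 19 all-E bis-acetonide of 5,6,5',6'-tetrahydro-β,β-carotene-3,4,3',4'-tetrol
Conditions: SmI2 (5 equiv), THF–DMPU, −78 → −20 °C, dark; air, aq. NaHCO3
Reagents that add atoms: none
Why: Julia–Lythgoe reductive elimination: electron transfer expels benzoate and benzenesulfinate to form C7=C8 and C7'=C8', the equilibrating intermediate favouring the E-alkene next to the branched ring carbon; in the aprotic medium an electron taken up by the polyene can only be discharged by loss of the allylic benzoate.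

Step 12
Reactants: 19
Product: 20 (3R,4S,5R,6R,3'R,4'S,5'R,6'R)-5,6,5',6'-tetrahydro-β,β-carotene-3,4,3',4'-tetrol
Conditions: 2 M aq. HCl–THF, 0 °C → rt, dark, Ar
Reagents that add atoms: none
Why: Acid hydrolysis of the cis-fused dioxolanes; the two hydroxyls are on a saturated ring and not allylic, so dilute acid should not ionise them, and the polyene should tolerate brief exposure in the dark.

Step 13
Reactants: 20
Product: 22 target 4,4'-bis(hydrogen sulfate), via bis(dibutylstannylene) acetal 21 (not isolated)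
Conditions: Bu2SnO (2.2 equiv), MeOH–toluene, 65 °C, evaporate; SO3·NMe3 (2.5 equiv), 1,4-dioxane, rt; Dowex 50W (H+ form), MeOH, 0 °C
Reagents that add atoms: sulfur trioxide–trimethylamine complex, C[N+](C)(C)S(=O)(=O)[O-]
Why: Stannylene-acetal-directed sulfation: in the five-membered tin acetal of a cis-diol on a chair the equatorial oxygen is the nucleophilic one, here O4, whereas O3 is axial and syn-diaxial to a C1 methyl, so each ring should be sulfated once at O4.

**Compound list**

1 | (S)-glycidol, (2S)-oxiran-2-ylmethanol | OC[C@H]1CO1 | starting material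
2 | isopropenylmagnesium bromide | CC(=C)[Mg]Br | starting material
3 | (R)-4-methylpent-4-ene-1,2-diol | O[C@@H](CO)CC(C)=C | intermediate
4 | (R)-4-methyl-1,2-bis(triethylsilyloxy)pent-4-ene | CC[Si](CC)(CC)O[C@@H](CO[Si](CC)(CC)CC)CC(C)=C | intermediate
5 | (R)-4-methyl-2-(triethylsilyloxy)pent-4-enal | CC[Si](CC)(CC)O[C@@H](C=O)CC(C)=C | intermediate
6 | (S)-4-benzyl-3-propionyloxazolidin-2-one | CCC(=O)N1[C@@H](Cc2ccccc2)COC1=O | starting material
7 | Z-dibutylboron enolate of 6 | C/C=C(\OB(CCCC)CCCC)N1[C@@H](Cc2ccccc2)COC1=O | intermediate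
8 | (S)-4-benzyl-3-[(2S,3S,4R)-3-hydroxy-2,6-dimethyl-4-(triethylsilyloxy)hept-6-enoyl]oxazolidin-2-one | O=C(N1[C@@H](Cc2ccccc2)COC1=O)[C@@H](C)[C@H](O)[C@H](O[Si](CC)(CC)CC)CC(C)=C | intermediate
9 | (2S,3S,4R)-3-hydroxy-N-methoxy-N,2,6-trimethyl-4-(triethylsilyloxy)hept-6-enamide | CON(C)C(=O)[C@@H](C)[C@H](O)[C@H](O[Si](CC)(CC)CC)CC(C)=C | intermediate
10 | (2S)-2-[(4S,5R)-2,2-dimethyl-5-(2-methylprop-2-enyl)-1,3-dioxolan-4-yl]-N-methoxy-N-methylpropanamide | CON(C)C(=O)[C@@H](C)[C@@H]1OC(C)(C)O[C@@H]1CC(C)=C | intermediate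
11 | (2S)-2-[(4S,5R)-2,2-dimethyl-5-(2-methylprop-2-enyl)-1,3-dioxolan-4-yl]propanal | O=C[C@@H](C)[C@@H]1OC(C)(C)O[C@@H]1CC(C)=C | intermediate
12 | diethyl [(phenylsulfonyl)methyl]phosphonate | CCOP(=O)(CS(=O)(=O)c1ccccc1)OCC | starting material
13 | (4R,5S)-2,2-dimethyl-4-(2-methylprop-2-enyl)-5-[(2R,3E)-4-(phenylsulfonyl)but-3-en-2-yl]-1,3-dioxolane | O=S(=O)(c1ccccc1)/C=C/[C@@H](C)[C@@H]1OC(C)(C)O[C@@H]1CC(C)=C | intermediate
14 | (3aS,4R,5R,7aR)-2,2,4,6,6-pentamethyl-5-[(phenylsulfonyl)methyl]hexahydro-1,3-benzodioxole (target numbering 3R,4S,5R,6R) | O=S(=O)(c1ccccc1)C[C@@H]1[C@@H](C)[C@@H]2OC(C)(C)O[C@@H]2CC1(C)C | intermediate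
15 | crocetindial, (2E,4E,6E,8E,10E,12E,14E)-2,6,11,15-tetramethylhexadeca-2,4,6,8,10,12,14-heptaenedial | O=C/C(C)=C/C=C/C(C)=C/C=C/C=C(C)/C=C/C=C(C)/C=O | starting material
16 | C7-lithio derivative of 14 | [Li]C(S(=O)(=O)c1ccccc1)[C@@H]1[C@@H](C)[C@@H]2OC(C)(C)O[C@@H]2CC1(C)C | intermediate
17 | dilithium 8,8'-dialkoxide from twofold addition of 16 to 15 (C7, C8, C7', C8' as mixtures) | CC(/C=C/C=C(C)/C(O[Li])C(S(=O)(=O)c1ccccc1)[C@@H]1[C@@H](C)[C@@H]2OC(C)(C)O[C@@H]2CC1(C)C)=C\C=C\C=C(C)\C=C\C=C(C)\C(O[Li])C(S(=O)(=O)c1ccccc1)[C@@H]1[C@@H](C)[C@@H]2OC(C)(C)O[C@@H]2CC1(C)C | intermediate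
18 | 8,8'-bis(benzoyloxy)-7,7'-bis(phenylsulfonyl)-7,8,7',8'-tetrahydro derivative of 19 (C7, C8, C7', C8' as mixtures) | CC(/C=C/C=C(C)/C(OC(=O)c1ccccc1)C(S(=O)(=O)c1ccccc1)[C@@H]1[C@@H](C)[C@@H]2OC(C)(C)O[C@@H]2CC1(C)C)=C\C=C\C=C(C)\C=C\C=C(C)\C(OC(=O)c1ccccc1)C(S(=O)(=O)c1ccccc1)[C@@H]1[C@@H](C)[C@@H]2OC(C)(C)O[C@@H]2CC1(C)C | intermediate
19 | (3R,4S,5R,6R,3'R,4'S,5'R,6'R)-3,4:3',4'-di-O-isopropylidene-5,6,5',6'-tetrahydro-β,β-carotene-3,4,3',4'-tetrol (all-E) | CC(/C=C/C=C(C)/C=C/[C@@H]1[C@@H](C)[C@@H]2OC(C)(C)O[C@@H]2CC1(C)C)=C\C=C\C=C(C)\C=C\C=C(C)\C=C\[C@@H]1[C@@H](C)[C@@H]2OC(C)(C)O[C@@H]2CC1(C)C | intermediate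
20 | (3R,4S,5R,6R,3'R,4'S,5'R,6'R)-5,6,5',6'-tetrahydro-β,β-carotene-3,4,3',4'-tetrol (all-E) | CC(/C=C/C=C(C)/C=C/[C@@H]1[C@@H](C)[C@H](O)[C@H](O)CC1(C)C)=C\C=C\C=C(C)\C=C\C=C(C)\C=C\[C@@H]1[C@@H](C)[C@H](O)[C@H](O)CC1(C)C | intermediate
21 | 3,4:3',4'-bis-O-(dibutylstannylene) acetal of 20 | CC(/C=C/C=C(C)/C=C/[C@@H]1[C@@H](C)[C@@H]2O[Sn](CCCC)(CCCC)O[C@@H]2CC1(C)C)=C\C=C\C=C(C)\C=C\C=C(C)\C=C\[C@@H]1[C@@H](C)[C@@H]2O[Sn](CCCC)(CCCC)O[C@@H]2CC1(C)C | intermediate
22 | (3R,4S,5R,6R,3'R,4'S,5'R,6'R)-5,6,5',6'-tetrahydro-β,β-carotene-3,4,3',4'-tetrol 4,4'-bis(hydrogen sulfate) (CNP0202532.2) | CC(/C=C/C=C(C)/C=C/[C@@H]1[C@@H](C)[C@H](OS(=O)(=O)O)[C@H](O)CC1(C)C)=C\C=C\C=C(C)\C=C\C=C(C)\C=C\[C@@H]1[C@@H](C)[C@H](OS(=O)(=O)O)[C@H](O)CC1(C)C | target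

**Summary**

Total step count: 13. Longest linear sequence: 13 steps (1 → 22); 15 enters in step 10.

Steps most likely to fail:

1. Step 9. The tertiary radical may be reduced by a second hydrogen-atom transfer (net hydrogenation of the isopropenyl group), or hydride may attack the vinyl sulfone, before the ring closes. Closure through a less ordered transition state would also erode the configuration at C6. The fallback addresses the first two processes. It sets out from 10 and returns at 14, generating the same C1 radical without any metal hydride. Mukaiyama hydration of the isopropenyl group of 10 (Co(acac)2, PhSiH3, O2, i-PrOH) would give the tertiary alcohol F1. Reduction with i-Bu2AlH (THF, −78 °C) gives the hydroxy aldehyde F2, and olefination with 12 (LiCl, DBU, MeCN) gives the hydroxy vinyl sulfone F3. Acylation with N-phthalimidoyl chlorooxalate (from (COCl)2 and N-hydroxyphthalimide; Et3N, DMAP, THF) gives the N-phthalimidoyl oxalate F4. Visible-light photoredox fragmentation (Ru(bpy)3(PF6)2, Hantzsch ester, i-Pr2NEt·HBF4, THF–CH2Cl2, blue light) then releases two CO2 and the tertiary radical, which closes 6-exo onto C6 to give 14.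

2. Step 11. Electron transfer to the long polyene can compete with fragmentation of the benzoate/sulfone pairs, leading to partial reduction or geometric scrambling, and the twofold elimination may stop after one end. The fallback sets out from 14 and returns at 20, forming C7=C8 on a small fragment and assembling the polyene by a C15 + C10 + C15 Wittig reaction. The lithiated sulfone from 14 (n-BuLi, THF, −78 °C) is added to ethyl (E)-3-methyl-4-oxobut-2-enoate and benzoylated in the flask to the benzoyloxy sulfone ester F5. SmI2 in THF–DMPU, now acting on a simple enoate, gives the (7E,9E)-dienoate F6, and i-Bu2AlH gives the dienol F7. Ph3P·HBr in MeOH gives the C15 phosphonium bromide F8, with exchange of the acetonide to the free 3,4-diol. Twofold Wittig reaction with 2,7-dimethylocta-2,4,6-trienedial (NaOMe, MeOH–CH2Cl2), then thermal equilibration of the C11=C12 isomers in hot ethanol, gives 20.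

3. Step 13. Stannylene activation may not discriminate O4 from O3 well enough, or a ring may be sulfated twice, giving regioisomeric sulfates that are hard to separate. The fallback sets out from 20 and returns at 22, fixing the regiochemistry on chromatographable silyl ethers before any sulfate is present. Selective silylation of the equatorial hydroxyls (Et3SiCl, imidazole, DMF, −20 °C) gives the 4,4'-bis(triethylsilyl) ether F9. TBSOTf with 2,6-lutidine gives the fully silylated tetrol F10. Selective removal of the triethylsilyl groups (PPTS, MeOH–CH2Cl2, 0 °C) gives the 3,3'-bis(TBS) 4,4'-diol F11. Sulfation with SO3·pyridine in DMF gives the protected disulfate F12, and Bu4NF in THF followed by cation exchange gives 22.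

**Further compounds**

F1 | step 9 | (2S)-2-[(4S,5R)-5-(2-hydroxy-2-methylpropyl)-2,2-dimethyl-1,3-dioxolan-4-yl]-N-methoxy-N-methylpropanamide | CON(C)C(=O)[C@@H](C)[C@@H]1OC(C)(C)O[C@@H]1CC(C)(C)O
F2 | step 9 | (2S)-2-[(4S,5R)-5-(2-hydroxy-2-methylpropyl)-2,2-dimethyl-1,3-dioxolan-4-yl]propanal | O=C[C@@H](C)[C@@H]1OC(C)(C)O[C@@H]1CC(C)(C)O
F3 | step 9 | 1-{(4R,5S)-2,2-dimethyl-5-[(2R,3E)-4-(phenylsulfonyl)but-3-en-2-yl]-1,3-dioxolan-4-yl}-2-methylpropan-2-ol | O=S(=O)(c1ccccc1)/C=C/[C@@H](C)[C@@H]1OC(C)(C)O[C@@H]1CC(C)(C)O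
F4 | step 9 | N-phthalimidoyl oxalate of F3 (mixed oxalate of the tertiary alcohol and N-hydroxyphthalimide) | O=S(=O)(c1ccccc1)/C=C/[C@@H](C)[C@@H]1OC(C)(C)O[C@@H]1CC(C)(C)OC(=O)C(=O)ON1C(=O)c2ccccc2C1=O
F5 | step 11 | ethyl (2E)-4-(benzoyloxy)-3-methyl-5-[(3aS,4R,5R,7aR)-2,2,4,6,6-pentamethylhexahydro-1,3-benzodioxol-5-yl]-5-(phenylsulfonyl)pent-2-enoate (C7, C8 as mixtures) | CCOC(=O)/C=C(\C)C(OC(=O)c1ccccc1)C(S(=O)(=O)c1ccccc1)[C@@H]1[C@@H](C)[C@@H]2OC(C)(C)O[C@@H]2CC1(C)C
F6 | step 11 | ethyl (2E,4E)-3-methyl-5-[(3aS,4R,5R,7aR)-2,2,4,6,6-pentamethylhexahydro-1,3-benzodioxol-5-yl]penta-2,4-dienoate | CCOC(=O)/C=C(C)/C=C/[C@@H]1[C@@H](C)[C@@H]2OC(C)(C)O[C@@H]2CC1(C)C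
F7 | step 11 | (2E,4E)-3-methyl-5-[(3aS,4R,5R,7aR)-2,2,4,6,6-pentamethylhexahydro-1,3-benzodioxol-5-yl]penta-2,4-dien-1-ol | OC/C=C(C)/C=C/[C@@H]1[C@@H](C)[C@@H]2OC(C)(C)O[C@@H]2CC1(C)C
F8 | step 11 | {(2E,4E)-5-[(1R,2R,3S,4R)-3,4-dihydroxy-2,6,6-trimethylcyclohexyl]-3-methylpenta-2,4-dienyl}triphenylphosphonium bromide | [Br-].c1ccccc1[P+](c1ccccc1)(c1ccccc1)C/C=C(C)/C=C/[C@@H]1[C@@H](C)[C@H](O)[C@H](O)CC1(C)C
F9 | step 13 | 4,4'-bis-O-(triethylsilyl) ether of 20 | CC(/C=C/C=C(C)/C=C/[C@@H]1[C@@H](C)[C@H](O[Si](CC)(CC)CC)[C@H](O)CC1(C)C)=C\C=C\C=C(C)\C=C\C=C(C)\C=C\[C@@H]1[C@@H](C)[C@H](O[Si](CC)(CC)CC)[C@H](O)CC1(C)C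
F10 | step 13 | 3,3'-bis-O-(tert-butyldimethylsilyl)-4,4'-bis-O-(triethylsilyl) ether of 20 | CC(/C=C/C=C(C)/C=C/[C@@H]1[C@@H](C)[C@H](O[Si](CC)(CC)CC)[C@H](O[Si](C)(C)C(C)(C)C)CC1(C)C)=C\C=C\C=C(C)\C=C\C=C(C)\C=C\[C@@H]1[C@@H](C)[C@H](O[Si](CC)(CC)CC)[C@H](O[Si](C)(C)C(C)(C)C)CC1(C)C
F11 | step 13 | 3,3'-bis-O-(tert-butyldimethylsilyl) ether of 20 (4,4'-diol) | CC(/C=C/C=C(C)/C=C/[C@@H]1[C@@H](C)[C@H](O)[C@H](O[Si](C)(C)C(C)(C)C)CC1(C)C)=C\C=C\C=C(C)\C=C\C=C(C)\C=C\[C@@H]1[C@@H](C)[C@H](O)[C@H](O[Si](C)(C)C(C)(C)C)CC1(C)C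
F12 | step 13 | 3,3'-bis-O-(tert-butyldimethylsilyl) ether of 22 (4,4'-bis(hydrogen sulfate)) | CC(/C=C/C=C(C)/C=C/[C@@H]1[C@@H](C)[C@H](OS(=O)(=O)O)[C@H](O[Si](C)(C)C(C)(C)C)CC1(C)C)=C\C=C\C=C(C)\C=C\C=C(C)\C=C\[C@@H]1[C@@H](C)[C@H](OS(=O)(=O)O)[C@H](O[Si](C)(C)C(C)(C)C)CC1(C)C
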